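The cyclohexene is cut at the C1–C6 bond (C1 carries the C7 methylene ether, C2 the ring methyl, C5 the acyloxy group, C6 the gem-dimethyl group). C1 is flanked by C7 and C2 in the pattern of a β-keto ester α-carbon and is attached to quaternary C6, which a trisubstituted epoxide can supply as a tertiary cation. One Lewis-acid step thus closes the six-membered carbocycle, makes the bond to the quaternary carbon and passes the epoxide stereocentre on as the C5 carbinol. Its precursor is the open-chain (R)-epoxy β-keto ester 8. A later bridged lactone turns C1 into a bridgehead, so the C2 ketone enolises only toward C3.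

Key step: step 4

Remark on the chemistry: the epoxide is set on a Weinreb amide and the β-keto ester is assembled afterwards, since KHSO5 and dioxiranes hydroxylate and cleave β-keto ester enolates at the pH of the epoxidation; 9 is drawn as its cis isomer, and its C1 epimer and enol should converge on lactone 10.

Step 1
Reactants: 1 N-methoxy-N-methylacetamide; 2 prenyl bromide (1-bromo-3-methylbut-2-ene)
Product: 4 N-methoxy-N,5-dimethylhex-4-enamide, via lithium amide enolate 3 (not isolated)
Conditions: LiN(i-Pr)2, THF, −78 °C; then 2, −78 → −30 °C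
Reagents that add atoms: none
Why: Alkylation of a Weinreb amide enolate (SN2 at the primary allylic bromide) should proceed cleanly at low temperature, where the lithium enolate does not fragment, and attack at the unhindered CH2 terminus of prenyl bromide is expected over SN2'.

Step 2
Reactants: 4 N-methoxy-N,5-dimethylhex-4-enamide
Product: 5 3-[(2R)-3,3-dimethyloxiran-2-yl]-N-methoxy-N-methylpropanamide
Conditions: D-fructose-derived Shi ketone (30 mol%), KHSO5 (as 2KHSO5·KHSO4·K2SO4), K2CO3, Bu4NHSO4 (cat.), MeCN–CH2(OMe)2–aq. Na2B4O7 buffer, 0 °C
Reagents that add atoms: potassium peroxymonosulfate, [K+].[O-]S(=O)(=O)OO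
Why: Shi asymmetric epoxidation, in which the dioxirane formed from the D-fructose-derived ketone transfers oxygen to the electron-rich trisubstituted alkene through a spiro transition state that should deliver the (R)-epoxide (the future C5 centre), while the amide offers no enolisable 1,3-dicarbonyl unit to the oxidant.

Step 3
Reactants: 5 3-[(2R)-3,3-dimethyloxiran-2-yl]-N-methoxy-N-methylpropanamide; 6 methyl acetate
Product: 8 methyl (6R)-6,7-epoxy-7-methyl-3-oxooctanoate, via lithium ester enolate 7 (not isolated)
Conditions: 6 (3 equiv), LiN(i-Pr)2 (3 equiv), THF, −78 °C; then 5, −78 → −40 °C; aqueous work-up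
Reagents that add atoms: none
Why: Acylation of an ester enolate by a Weinreb amide (crossed Claisen-type condensation), in which the chelated tetrahedral adduct and deprotonation of the product by excess enolate prevent over-addition, and the trisubstituted epoxide is inert to the enolate at low temperature.

Step 4
Reactants: 8 methyl (6R)-6,7-epoxy-7-methyl-3-oxooctanoate
Product: 9 methyl (1R,3R)-3-hydroxy-2,2-dimethyl-6-oxocyclohexane-1-carboxylate
Conditions: SnCl4 (2.2 equiv), CH2Cl2, −78 → −20 °C
Reagents that add atoms: none
Why: SnCl4 binds the keto ester as a chelated enol and activates the oxirane oxygen; heterolysis of the O–C6 bond (ring numbering) develops positive charge on the dimethyl-substituted carbon, which is captured by the enol carbon C1 in a chair-like array, so that the C1–C6 bond forms and the former epoxide oxygen stays on C5 as the hydroxyl. The closest known reaction type is the Lewis-acid-promoted, epoxide-initiated cationic cyclisation terminated by a β-dicarbonyl enol, the oxirane counterpart of the SnCl4 cyclisation of unsaturated β-keto esters. The one ring formed, the six-membered carbocycle C1–C6, closes in the 6-endo-tet mode with respect to the epoxide and 6-(enolendo) with respect to the nucleophile. C5 is not involved in bond breaking and keeps the R configuration of the epoxide; the new centre C1 is the α-carbon of a β-keto ester, so it should settle as the diequatorial cis isomer under thermodynamic control and is fixed as cis in any case by the lactone of step 5. The step needs opening at the tertiary and not the secondary oxirane carbon and C- rather than O-alkylation of the enol: the first follows from Markovnikov ionisation at the only cation-stabilising carbon, the second because a tert-alkyl enol ether formed by O-attack can re-ionise under the Lewis acid whereas C–C bond formation is irreversible.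

Step 5
Reactants: 9 methyl (1R,3R)-3-hydroxy-2,2-dimethyl-6-oxocyclohexane-1-carboxylate
Product: 10 (1R,5R)-8,8-dimethyl-6-oxabicyclo[3.2.1]octane-2,7-dione
Conditions: CSA (10 mol%), toluene, reflux, 4 Å molecular sieves (removal of MeOH)
Reagents that add atoms: none
Why: Acid-catalysed lactonisation (intramolecular transesterification) of the γ-hydroxy ester, in which only the cis isomer can bridge C1 and C5 as a five-membered lactone, the acid equilibrates C1 through the β-keto ester enol so that all material should funnel into 10, and removal of methanol drives the closure.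

Step 6
Reactants: 10 (1R,5R)-8,8-dimethyl-6-oxabicyclo[3.2.1]octane-2,7-dione
Product: 12 (1R,5R)-8,8-dimethyl-7-oxo-6-oxabicyclo[3.2.1]oct-2-en-2-yl trifluoromethanesulfonate, via potassium enolate 11 (not isolated)
Conditions: KN(SiMe3)2, THF, −78 °C; then PhNTf2, −78 → 0 °C
Reagents that add atoms: N-phenylbis(trifluoromethanesulfonimide), O=S(=O)(N(c1ccccc1)S(=O)(=O)C(F)(F)F)C(F)(F)F
Why: Regiospecific enolate O-triflation, since C1 is now a bridgehead of the bicyclo[3.2.1] lactone and by Bredt's rule can neither be deprotonated nor epimerised, so the hindered amide base can only remove a C3 proton and a single C2=C3 enol triflate should result.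

Step 7
Reactants: 12 (1R,5R)-8,8-dimethyl-7-oxo-6-oxabicyclo[3.2.1]oct-2-en-2-yl trifluoromethanesulfonate
Product: 13 (1S,5R)-2,8,8-trimethyl-6-oxabicyclo[3.2.1]oct-2-en-7-one
Conditions: MeZnCl, Pd(PPh3)4 (5 mol%), THF, 0 °C → rt
Reagents that add atoms: methylzinc chloride, C[Zn]Cl
Why: Negishi cross-coupling, in which zerovalent palladium inserts into the alkenyl C–OTf bond, methyl is transferred from zinc and reductive elimination gives the trisubstituted alkene, the organozinc leaving the lactone untouched and the bridgehead preventing migration of the double bond (the C1 descriptor becomes S only because the CIP priorities change).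

Step 8
Reactants: 13 (1S,5R)-2,8,8-trimethyl-6-oxabicyclo[3.2.1]oct-2-en-7-one
Product: 14 (1R,5S)-5-(hydroxymethyl)-4,6,6-trimethylcyclohex-3-en-1-ol
Conditions: LiAlH4, THF, 0 °C → rt; aqueous work-up
Reagents that add atoms: none
Why: Hydride reduction of the lactone to the diol touches no stereocentre, so the cis relation of the C7 hydroxymethyl group and the C5 hydroxyl is carried over from the lactone bridge.

Step 9
Reactants: 14 (1R,5S)-5-(hydroxymethyl)-4,6,6-trimethylcyclohex-3-en-1-ol; 15 umbelliferone (7-hydroxy-2H-chromen-2-one)
Product: 16 7-{[(1S,5R)-5-hydroxy-2,6,6-trimethylcyclohex-2-en-1-yl]methoxy}-2H-chromen-2-one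
Conditions: PPh3, DIAD, THF, 0 °C → rt
Reagents that add atoms: none
Why: Mitsunobu etherification, in which the acidic phenol protonates the betaine, the primary hydroxyl is activated in preference to the neopentylic secondary one, and SN2 attack of the phenoxide at the non-stereogenic C7 should give the aryl ether with C5 untouched.

Step 10
Reactants: 16 7-{[(1S,5R)-5-hydroxy-2,6,6-trimethylcyclohex-2-en-1-yl]methoxy}-2H-chromen-2-one; 17 (R)-2-methylbutanoic acid
Product: 18 (1R,5S)-4,6,6-trimethyl-5-{[(2-oxo-2H-chromen-7-yl)oxy]methyl}cyclohex-3-en-1-yl (2R)-2-methylbutanoate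
Conditions: DCC, DMAP (cat.), CH2Cl2, 0 °C → rt
Reagents that add atoms: none
Why: Steglich esterification transfers the acyl group to the C5 oxygen without breaking the C5–O bond, so C5 stays R, and the α-centre of the saturated acid is not expected to epimerise under these mild conditions.

Compound list
1 | N-methoxy-N-methylacetamide | CC(=O)N(C)OC | starting material
2 | prenyl bromide (1-bromo-3-methylbut-2-ene) | CC(C)=CCBr | starting material
3 | lithium 1-[methoxy(methyl)amino]ethen-1-olate (lithium enolate of 1) | [Li]OC(=C)N(C)OC | intermediate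
4 | N-methoxy-N,5-dimethylhex-4-enamide | CC(C)=CCCC(=O)N(C)OC | intermediate
5 | 3-[(2R)-3,3-dimethyloxiran-2-yl]-N-methoxy-N-methylpropanamide | CC1(C)O[C@@H]1CCC(=O)N(C)OC | intermediate
6 | methyl acetate | CC(=O)OC | starting material
7 | lithium 1-methoxyethen-1-olate (lithium enolate of 6) | [Li]OC(=C)OC | intermediate
8 | methyl (6R)-6,7-epoxy-7-methyl-3-oxooctanoate | CC1(C)O[C@@H]1CCC(=O)CC(=O)OC | intermediate
9 | methyl (1R,3R)-3-hydroxy-2,2-dimethyl-6-oxocyclohexane-1-carboxylate (cis) | O[C@@H]1CCC(=O)[C@H](C(=O)OC)C1(C)C | intermediate
10 | (1R,5R)-8,8-dimethyl-6-oxabicyclo[3.2.1]octane-2,7-dione | O1[C@@H]2CCC(=O)[C@H](C1=O)C2(C)C | intermediate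
11 | potassium (1R,5R)-8,8-dimethyl-7-oxo-6-oxabicyclo[3.2.1]oct-2-en-2-olate | O1[C@@H]2CC=C(O[K])[C@H](C1=O)C2(C)C | intermediate
12 | (1R,5R)-8,8-dimethyl-7-oxo-6-oxabicyclo[3.2.1]oct-2-en-2-yl trifluoromethanesulfonate | O1[C@@H]2CC=C(OS(=O)(=O)C(F)(F)F)[C@H](C1=O)C2(C)C | intermediate
13 | (1S,5R)-2,8,8-trimethyl-6-oxabicyclo[3.2.1]oct-2-en-7-one | O1[C@@H]2CC=C(C)[C@H](C1=O)C2(C)C | intermediate
14 | (1R,5S)-5-(hydroxymethyl)-4,6,6-trimethylcyclohex-3-en-1-ol | O[C@@H]1CC=C(C)[C@H](CO)C1(C)C | intermediate
15 | umbelliferone (7-hydroxy-2H-chromen-2-one) | O=c1ccc2ccc(O)cc2o1 | starting material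
16 | 7-{[(1S,5R)-5-hydroxy-2,6,6-trimethylcyclohex-2-en-1-yl]methoxy}-2H-chromen-2-one | O[C@@H]1CC=C(C)[C@H](COc2ccc3ccc(=O)oc3c2)C1(C)C | intermediate
17 | (R)-2-methylbutanoic acid | CC[C@@H](C)C(=O)O | starting material
18 | (1R,5S)-4,6,6-trimethyl-5-{[(2-oxo-2H-chromen-7-yl)oxy]methyl}cyclohex-3-en-1-yl (2R)-2-methylbutanoate | CC[C@@H](C)C(=O)O[C@@H]1CC=C(C)[C@H](COc2ccc3ccc(=O)oc3c2)C1(C)C | target

Total step count: 10. Longest linear sequence: 10 steps (1 and 2 to 18).

Steps most likely to fail

Step 4. Capture of the opening epoxide by the enol oxygen (giving a cyclic enol ether) or a 1,2-hydride shift to a ketone may outrun C–C bond formation. The fallback sets out from 8, which is converted with NaH and TBSCl in THF at 0 °C into methyl (2Z)-3-[(tert-butyldimethylsilyl)oxy]-5-[(2R)-3,3-dimethyloxiran-2-yl]pent-2-enoate F1. This silyl enol ether is then cyclised with MeAlCl2 in CH2Cl2 at −78 °C, an epoxide-initiated cyclisation terminated by a silyl enol ether (a tert-alkylation of the Mukaiyama type). The oxygen is blocked, so only the enol carbon can attack. A work-up with HF·pyridine removes silicon, including any that has moved to the C5 oxygen, and the route is rejoined at 9.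

Step 9. Intramolecular capture of the activated primary oxygen by the cis C5 hydroxyl (cyclodehydration to a bridged ether) or β-elimination may compete with attack of the phenoxide at the β-branched primary carbon. The fallback sets out from 14. The primary hydroxyl is silylated (TBSCl, imidazole, DMF, 0 °C) to (1R,5S)-5-{[(tert-butyldimethylsilyl)oxy]methyl}-4,6,6-trimethylcyclohex-3-en-1-ol F2. The secondary hydroxyl is then acylated with 17 (DCC, DMAP, CH2Cl2) to (1R,5S)-5-{[(tert-butyldimethylsilyl)oxy]methyl}-4,6,6-trimethylcyclohex-3-en-1-yl (2R)-2-methylbutanoate F3. Silicon is removed with HF·pyridine in THF to give (1R,5S)-5-(hydroxymethyl)-4,6,6-trimethylcyclohex-3-en-1-yl (2R)-2-methylbutanoate F4. The Mitsunobu etherification with 15 (PPh3, DIAD, THF) is then run on this mono-alcohol, which has no second hydroxyl, and the route is rejoined at the target 18 without passing through 16.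

Step 6. Attack of base or adventitious alkoxide on the strained, non-enolisable β-keto lactone (retro-Claisen opening of C1–C2 or cleavage of the lactone) may compete with deprotonation at C3, and the later coupling at the hindered C2 may be slow. The fallback sets out from 10 and uses carbonyl addition instead of an enolate. The organocerium reagent from MeMgBr and CeCl3 (THF, −78 °C) should add to the ketone in preference to the lactone, giving (1R,5R)-2-hydroxy-2,8,8-trimethyl-6-oxabicyclo[3.2.1]octan-7-one F5 as either C2 epimer; retro-aldol cleavage is blocked because it would need a bridgehead enolate. Dehydration with SOCl2 and pyridine at 0 °C cannot place the alkene at bridgehead C1, so it should give the C2=C3 alkene, with any exocyclic isomer equilibrated by a trace of TsOH. The route is rejoined at 13, bypassing 12.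

Further compounds
F1 | step 4 | methyl (2Z)-3-[(tert-butyldimethylsilyl)oxy]-5-[(2R)-3,3-dimethyloxiran-2-yl]pent-2-enoate | CC1(C)O[C@@H]1CC/C(O[Si](C)(C)C(C)(C)C)=C/C(=O)OC
F2 | step 9 | (1R,5S)-5-{[(tert-butyldimethylsilyl)oxy]methyl}-4,6,6-trimethylcyclohex-3-en-1-ol | O[C@@H]1CC=C(C)[C@H](CO[Si](C)(C)C(C)(C)C)C1(C)C
F3 | step 9 | (1R,5S)-5-{[(tert-butyldimethylsilyl)oxy]methyl}-4,6,6-trimethylcyclohex-3-en-1-yl (2R)-2-methylbutanoate | CC[C@@H](C)C(=O)O[C@@H]1CC=C(C)[C@H](CO[Si](C)(C)C(C)(C)C)C1(C)C
F4 | step 9 | (1R,5S)-5-(hydroxymethyl)-4,6,6-trimethylcyclohex-3-en-1-yl (2R)-2-methylbutanoate | CC[C@@H](C)C(=O)O[C@@H]1CC=C(C)[C@H](CO)C1(C)C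
F5 | step 6 | (1R,5R)-2-hydroxy-2,8,8-trimethyl-6-oxabicyclo[3.2.1]octan-7-one (either C2 epimer) | O1[C@@H]2CCC(C)(O)[C@H](C1=O)C2(C)C
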